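A peak drawn between readings looks as exact as a reading, yet it carries their scatter.

| flask | starting material | remark | time |
|---|---|---|---|
| oak | 0.12 M | run made earlier |  |
| maple | 0.50 M | run made earlier |  |
| flask | 0.25 M |  | 10 h |

| run | time / h | ring / % | starting material / % |
|---|---|---|---|
| oak | 0.133 | 69 | 5 |
| oak | 0.250 | 53 | 1 |
| oak | 0.500 | 23 | 2 |
| oak | 1.33 | 0 | 2 |
| oak | 2.50 | 0 | 0 |
| oak | 6.00 | 3 | 0 |
| oak | 12.0 | 1 | 2 |
| maple | 0.133 | 66 | 5 |
| maple | 0.250 | 56 | 0 |
| maple | 0.500 | 28 | 0 |
| maple | 1.33 | 0 | 2 |
| maple | 2.50 | 0 | 3 |
| maple | 6.00 | 1 | 0 |
| maple | 12.0 | 0 | 1 |

(standard deviation of a reading: 2 percentage points)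

- in percentages every species weighs as the starting material in it: one open dimer or idle adduct counts as two
- for ring the idle adduct is counted in
- steps that have been proposed: 2 starting material <-> open dimer; starting material -> ring; starting material + ring <-> idle adduct; ring -> over-reaction product
- in an amount of ring, one idle adduct counts as one ring

- when, up to 10 h, the flask holds most ring
- the amount of ring, in percent of the starting material charged, at that time

Among the proposed steps, ring forms from starting material and passes on to over-reaction product, so my own reckoning reads two times from the runs. The feed time τf, in which starting material falls by a factor e, is 0.0444 h, read from 5 % left at 0.133 h in both the oak and maple runs. The fall time τd of ring, read from the pooled readings of both runs between 0.250 h and 0.500 h, is 0.329 h. The fall time is thus longer than the feed time, and the ratio ρ of fall time to feed time reads 7.41. For two first-order steps in line, the peak is ρ raised to minus one over (ρ minus one), which gives the 0.25 M flask an estimated 73.2 % of its charge at 0.103 h.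

The forecast says 73 % at 0.105 h, on the ground that “Both runs give the same percentage curves despite a fourfold difference in concentration”.

The flask holds most ring at 0.128 h, with 66.9 %.

    2 starting material ⇌ open dimer (K = 3.40 M⁻¹, k = 2.80 M⁻¹ min⁻¹)
    starting material → ring (k = 0.600 min⁻¹)
    starting material + ring ⇌ idle adduct, settled at all times (K = 12.0 M⁻¹)
    ring → over-reaction product (k = 0.0580 min⁻¹)

The passing of ring into over-reaction product holds the peak of this flask down by more than the open dimer step does: a run of this flask without it peaks at 100 %, against 66.9 % with it. The flask stands 6.3 percentage points below the height given by ρ, and a part of that gap belongs to the open dimer: without the dimer step this flask peaks at 70.0 %. The neighbour flask charged with 0.062 M of starting material reaches 72.8 %, level with the 73.2 % from ρ.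

All runs were generated by integration from invented constants, and the scatter is random.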